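## Retrosynthetic overview

1. Target 17 comes from aldol adduct 15 by C7‑O acetylation and removal of the C12 O‑TMS group; 15 comes from a C7–C8 anti‑aldol between iodo‑enone 9 (ring plus ω‑chain) and Z‑enal 14 (α‑chain).
2. Iodo‑enone 9 comes from (S)‑hydroxy‑enone 6 by Lindlar reduction, silylation and α‑iodination.
3. Hydroxy‑enone 6 comes from forming the C12–C13 bond: a Cu(I)‑catalysed enantioselective propargyl–carbonyl coupling of oct‑2‑ynyl boronate 3 (from hept‑1‑yne) with mono‑ketal 5 of cyclopent‑4‑ene‑1,3‑dione. This sets C12 and is the proposed new method.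
4. Z‑enal 14 comes from hex‑5‑ynoic acid by hydroxymethylation, esterification, Lindlar reduction and oxidation.
5. Rings: the only ring (the cyclopentenone) is bought intact as cyclopent‑4‑ene‑1,3‑dione; no ring‑forming step is needed.

Assumptions: prostanoid numbering is used (C1 ester to C20; C7 = CH‑OAc, C8 = ring CH, C12 = ring carbinol), and the target is (5Z,14Z,7S,8R,12S). BINAP is taken as the enantiomer that gives the (S)‑carbinol in Step 4; the first run will show which this is.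

## Route

**Step 1**
Reactants: 1, hept‑1‑yne
Product: 2, 2‑(hept‑1‑yn‑1‑yl)‑4,4,5,5‑tetramethyl‑1,3,2‑dioxaborolane
Conditions: n‑BuLi, THF, −78 °C; i‑PrOBpin, −78 °C; HCl·Et2O, −78 °C → rt
Reagents that add atoms: 2‑isopropoxy‑4,4,5,5‑tetramethyl‑1,3,2‑dioxaborolane, CC(C)OB1OC(C)(C)C(C)(C)O1
Why: Borylation of the lithium acetylide; anhydrous HCl collapses the alkynyl "ate" complex to the alkynyl boronate.

**Step 2**
Reactants: 2, 2‑(hept‑1‑yn‑1‑yl)‑4,4,5,5‑tetramethyl‑1,3,2‑dioxaborolane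
Product: 3, 4,4,5,5‑tetramethyl‑2‑(oct‑2‑yn‑1‑yl)‑1,3,2‑dioxaborolane
Conditions: BrCH2Cl, n‑BuLi, THF, −78 °C → rt
Reagents that add atoms: bromochloromethane, ClCBr
Why: Matteson homologation; in situ LiCH2Cl forms the boron ate complex and a 1,2‑alkynyl shift expels chloride, inserting the CH2 (future C13) and giving only the propargyl (not allenyl) boronate.

**Step 3**
Reactants: 4, cyclopent‑4‑ene‑1,3‑dione
Product: 5, 8,8‑dimethyl‑6,10‑dioxaspiro[4.5]dec‑3‑en‑2‑one
Conditions: 2,2‑dimethylpropane‑1,3‑diol (1.0 equiv), TsOH (cat.), benzene, reflux, Dean–Stark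
Reagents that add atoms: 2,2‑dimethylpropane‑1,3‑diol, OCC(C)(C)CO
Why: Acid‑catalysed mono‑ketalisation; it removes the acidic, base‑sensitive 1,3‑dione CH2 and leaves one ketone flanked by two sterically different groups, and the remaining enone carbonyl ketalises much more slowly.

**Step 4**
Reactants: 3, 4,4,5,5‑tetramethyl‑2‑(oct‑2‑yn‑1‑yl)‑1,3,2‑dioxaborolane; 5, 8,8‑dimethyl‑6,10‑dioxaspiro[4.5]dec‑3‑en‑2‑one
Product: 6, (S)‑4‑hydroxy‑4‑(oct‑2‑yn‑1‑yl)cyclopent‑2‑en‑1‑one
Conditions: 3 (1.3 equiv), Cu(O2C‑i‑Pr)2 (5 mol %), BINAP (6 mol %, whichever enantiomer leads to (S)‑6), LiOt‑Bu (8 mol %), THF, −40 °C; then 1 M aq HCl, THF, 0 °C → rt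
Reagents that add atoms: water (oxygen of the unmasked ketone), O
Why: Proposed new method: a Cu(I)–bisphosphine‑catalysed enantioselective propargyl–carbonyl coupling of a γ‑alkyl propargyl boronate with a masked cyclopentenedione; Cu–Ot‑Bu transmetalates with 3 in SE2′ fashion to give a (1‑pentylallenyl)copper–BINAP species, which adds to the ketone of 5 through a closed six‑membered SE2′ transition state at its unsubstituted CH2 terminus (bond formation at the pentyl‑bearing carbon would join two fully substituted carbons and is disfavoured), so only the homopropargylic 1,2‑adduct forms and the Cu alkoxide turns over with more 3; the ligand distinguishes the flat CH=CH flank from the bulky CH2–C(spiroketal) flank to set C12 (S after unmasking), and the acidic work‑up hydrolyses the allylic ketal to the enone; the closest known reaction type is Cu–BINAP‑catalysed asymmetric propargylation of simple aryl/alkyl ketones with the TMS‑substituted propargyl pinacol boronate (and Cu‑catalysed asymmetric allylboration of ketones).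

**Step 5**
Reactants: 6, (S)‑4‑hydroxy‑4‑(oct‑2‑yn‑1‑yl)cyclopent‑2‑en‑1‑one
Product: 7, (S)‑4‑hydroxy‑4‑[(2Z)‑oct‑2‑en‑1‑yl]cyclopent‑2‑en‑1‑one
Conditions: H2 (1 atm, 1.0 equiv uptake), Lindlar catalyst, quinoline, EtOAc, rt
Reagents that add atoms: none
Why: Lindlar semi‑hydrogenation (syn addition) gives the 14Z alkene; the poisoned catalyst reduces the alkyne far faster than the electron‑poor ring enone, and doing it here keeps Pd/H2 away from the later vinyl iodide.

**Step 6**
Reactants: 7, (S)‑4‑hydroxy‑4‑[(2Z)‑oct‑2‑en‑1‑yl]cyclopent‑2‑en‑1‑one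
Product: 8, (S)‑4‑[(2Z)‑oct‑2‑en‑1‑yl]‑4‑[(trimethylsilyl)oxy]cyclopent‑2‑en‑1‑one
Conditions: TMSCl, imidazole, DMF, 0 °C → rt
Reagents that add atoms: chlorotrimethylsilane, C[Si](C)(C)Cl
Why: Silylation of the tertiary alcohol; capping the β‑hydroxy ketone blocks retro‑aldol ring opening (which would racemise C12), prevents iodo‑etherification onto the homoallylic alkene, and keeps the oxygen substituent small for Step 12.

**Step 7**
Reactants: 8, (S)‑4‑[(2Z)‑oct‑2‑en‑1‑yl]‑4‑[(trimethylsilyl)oxy]cyclopent‑2‑en‑1‑one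
Product: 9, (S)‑2‑iodo‑4‑[(2Z)‑oct‑2‑en‑1‑yl]‑4‑[(trimethylsilyl)oxy]cyclopent‑2‑en‑1‑one
Conditions: I2, pyridine/CH2Cl2 (1:1), 0 °C → rt, dark
Reagents that add atoms: iodine, II
Why: Johnson α‑iodination of the enone (pyridine conjugate addition, iodination of the enolate, elimination) places iodine only at C10, and pyridine‑complexed I2 does not attack the isolated Z‑alkene.

**Step 8**
Reactants: 10, hex‑5‑ynoic acid
Product: 11, 7‑hydroxyhept‑5‑ynoic acid
Conditions: EtMgBr (2.2 equiv), THF, 0 → 40 °C; (CH2O)n, 40 °C; aq. NH4Cl/HCl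
Reagents that add atoms: formaldehyde (paraformaldehyde), C=O
Why: The carboxylate/acetylide dianion adds to formaldehyde (acetylide hydroxymethylation); working on the free acid avoids competing ester enolisation or addition.

**Step 9**
Reactants: 11, 7‑hydroxyhept‑5‑ynoic acid
Product: 12, methyl 7‑hydroxyhept‑5‑ynoate
Conditions: MeOH, H2SO4 (cat.), rt
Reagents that add atoms: methanol, CO
Why: Fischer esterification in methanol as solvent; the rigid alkyne prevents lactonisation.

**Step 10**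
Reactants: 12, methyl 7‑hydroxyhept‑5‑ynoate
Product: 13, methyl (5Z)‑7‑hydroxyhept‑5‑enoate
Conditions: H2 (1 atm), Lindlar catalyst, quinoline, EtOAc, rt
Reagents that add atoms: none
Why: Lindlar syn semi‑hydrogenation of the propargylic alcohol sets the 5Z alkene.

**Step 11**
Reactants: 13, methyl (5Z)‑7‑hydroxyhept‑5‑enoate
Product: 14, methyl (5Z)‑7‑oxohept‑5‑enoate
Conditions: Dess–Martin periodinane, NaHCO3, CH2Cl2, 0 °C; used at once
Reagents that add atoms: none
Why: Buffered, near‑neutral Dess–Martin oxidation of the allylic alcohol gives the Z‑enal without the acid/base exposure that causes Z→E isomerisation.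

**Step 12**
Reactants: 9, (S)‑2‑iodo‑4‑[(2Z)‑oct‑2‑en‑1‑yl]‑4‑[(trimethylsilyl)oxy]cyclopent‑2‑en‑1‑one; 14, methyl (5Z)‑7‑oxohept‑5‑enoate
Product: 15, methyl (5Z,7S)‑7‑hydroxy‑7‑[(1R,2S)‑4‑iodo‑2‑[(2Z)‑oct‑2‑en‑1‑yl]‑5‑oxo‑2‑[(trimethylsilyl)oxy]cyclopent‑3‑en‑1‑yl]hept‑5‑enoate
Conditions: Cy2BCl, Et3N, Et2O, −78 → 0 °C; 14, −78 °C; pH 7 buffer/MeOH/H2O2, 0 °C
Reagents that add atoms: none
Why: Boron‑mediated aldol of the only enolisable position (C8); the ring‑locked E‑enol borinate reacts through a Zimmerman–Traxler chair to give the anti (7S relative to 8R) aldol, and the aldehyde is expected to enter on the face anti to the C12 CH2 chain (syn to the small OSiMe3 oxygen, anti to the better σ‑donor C–C bond), which puts the α‑chain trans to the ω‑chain and sets C8 as R.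

**Step 13**
Reactants: 15, the aldol adduct above
Product: 16, methyl (5Z,7S)‑7‑(acetyloxy)‑7‑[(1R,2S)‑4‑iodo‑2‑[(2Z)‑oct‑2‑en‑1‑yl]‑5‑oxo‑2‑[(trimethylsilyl)oxy]cyclopent‑3‑en‑1‑yl]hept‑5‑enoate
Conditions: Ac2O, pyridine, DMAP (cat.), CH2Cl2, −10 → 0 °C
Reagents that add atoms: acetic anhydride, CC(=O)OC(C)=O
Why: Acylation of the only free (secondary) alcohol with retention at C7; low temperature and a weak base limit E1cB loss of the β‑acetoxy group.

**Step 14**
Reactants: 16, the silyl ether acetate above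
Product: 17, methyl (5Z,7S)‑7‑(acetyloxy)‑7‑[(1R,2S)‑2‑hydroxy‑4‑iodo‑2‑[(2Z)‑oct‑2‑en‑1‑yl]‑5‑oxocyclopent‑3‑en‑1‑yl]hept‑5‑enoate (7‑acetoxy‑7,8‑dihydroiodovulone I)
Conditions: HF·pyridine, pyridine/THF, 0 °C
Reagents that add atoms: none
Why: Fluoride‑mediated cleavage of the tertiary TMS ether under buffered, mildly acidic conditions that leave the β‑acetoxy ketone, vinyl iodide, allylic acetate, methyl ester and both Z‑alkenes untouched.

## Compound list

1 | hept‑1‑yne | CCCCCC#C | starting material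
2 | 2‑(hept‑1‑yn‑1‑yl)‑4,4,5,5‑tetramethyl‑1,3,2‑dioxaborolane | CCCCCC#CB1OC(C)(C)C(C)(C)O1 | intermediate
3 | 4,4,5,5‑tetramethyl‑2‑(oct‑2‑yn‑1‑yl)‑1,3,2‑dioxaborolane | CCCCCC#CCB1OC(C)(C)C(C)(C)O1 | intermediate
4 | cyclopent‑4‑ene‑1,3‑dione | O=C1CC(=O)C=C1 | starting material
5 | 8,8‑dimethyl‑6,10‑dioxaspiro[4.5]dec‑3‑en‑2‑one | O=C1C=CC2(C1)OCC(C)(C)CO2 | intermediate
6 | (S)‑4‑hydroxy‑4‑(oct‑2‑yn‑1‑yl)cyclopent‑2‑en‑1‑one | CCCCCC#CC[C@@]1(O)C=CC(=O)C1 | intermediate
7 | (S)‑4‑hydroxy‑4‑[(2Z)‑oct‑2‑en‑1‑yl]cyclopent‑2‑en‑1‑one | CCCCC/C=C\C[C@@]1(O)C=CC(=O)C1 | intermediate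
8 | (S)‑4‑[(2Z)‑oct‑2‑en‑1‑yl]‑4‑[(trimethylsilyl)oxy]cyclopent‑2‑en‑1‑one | CCCCC/C=C\C[C@@]1(O[Si](C)(C)C)C=CC(=O)C1 | intermediate
9 | (S)‑2‑iodo‑4‑[(2Z)‑oct‑2‑en‑1‑yl]‑4‑[(trimethylsilyl)oxy]cyclopent‑2‑en‑1‑one | CCCCC/C=C\C[C@@]1(O[Si](C)(C)C)C=C(I)C(=O)C1 | intermediate
10 | hex‑5‑ynoic acid | C#CCCCC(=O)O | starting material
11 | 7‑hydroxyhept‑5‑ynoic acid | OCC#CCCCC(=O)O | intermediate
12 | methyl 7‑hydroxyhept‑5‑ynoate | OCC#CCCCC(=O)OC | intermediate
13 | methyl (5Z)‑7‑hydroxyhept‑5‑enoate | OC/C=C\CCCC(=O)OC | intermediate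
14 | methyl (5Z)‑7‑oxohept‑5‑enoate | O=C/C=C\CCCC(=O)OC | intermediate
15 | methyl (5Z,7S)‑7‑hydroxy‑7‑[(1R,2S)‑4‑iodo‑2‑[(2Z)‑oct‑2‑en‑1‑yl]‑5‑oxo‑2‑[(trimethylsilyl)oxy]cyclopent‑3‑en‑1‑yl]hept‑5‑enoate | CCCCC/C=C\C[C@@]1(O[Si](C)(C)C)C=C(I)C(=O)[C@@H]1[C@H](/C=C\CCCC(=O)OC)O | intermediate
16 | methyl (5Z,7S)‑7‑(acetyloxy)‑7‑[(1R,2S)‑4‑iodo‑2‑[(2Z)‑oct‑2‑en‑1‑yl]‑5‑oxo‑2‑[(trimethylsilyl)oxy]cyclopent‑3‑en‑1‑yl]hept‑5‑enoate | CCCCC/C=C\C[C@@]1(O[Si](C)(C)C)C=C(I)C(=O)[C@@H]1[C@H](/C=C\CCCC(=O)OC)OC(C)=O | intermediate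
17 | methyl (5Z,7S)‑7‑(acetyloxy)‑7‑[(1R,2S)‑2‑hydroxy‑4‑iodo‑2‑[(2Z)‑oct‑2‑en‑1‑yl]‑5‑oxocyclopent‑3‑en‑1‑yl]hept‑5‑enoate (7‑acetoxy‑7,8‑dihydroiodovulone I) | CCCCC/C=C\C[C@@]1(O)C=C(I)C(=O)[C@@H]1[C@H](/C=C\CCCC(=O)OC)OC(C)=O | target

## Summary

Total step count: 14.

Longest linear sequence: 9 steps (Steps 1, 2, 4, 5, 6, 7, 12, 13, 14, from hept‑1‑yne). The other branches are 8 steps from cyclopent‑4‑ene‑1,3‑dione and 7 steps from hex‑5‑ynoic acid.

Three steps most likely to fail: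

1. **Step 4 (proposed new Cu‑catalysed asymmetric propargylation).** The risks are low ee on the enone–ketal, allenyl versus homopropargyl regiochemistry, and catalyst turnover. Fallback (known chemistry, chirality from the chiral pool): start from commercial (R)‑4‑(tert‑butyldimethylsilyloxy)cyclopent‑2‑en‑1‑one, add 3 to the ketone with an achiral Zn or Cu catalyst anti to the OTBS group, remove the silyl group with TBAF, and oxidise the secondary allylic alcohol with MnO2 to reach (S)‑6.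

2. **Step 12 (boron aldol of iodo‑enone 9 with Z‑enal 14).** The risks are facial selectivity at C8, anti selectivity at C7, lability of the α‑iodo‑enone, and Z→E isomerisation of the enal. Fallback: join the fragments before halogenation. Use the lithium or zinc enolate of non‑iodinated 8 with the ynal methyl 7‑oxohept‑5‑ynoate (Dess–Martin oxidation of 12), Lindlar‑reduce the C5 alkyne in the adduct, and carry out the I2/pyridine α‑iodination late, before acetylation and desilylation.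

3. **Step 2 (Matteson homologation with a 1,2‑alkynyl shift).** The risks are reversal of the alkynyl ate complex and formation of the allenyl isomer. Fallback: drop the propargyl reagent. Use commercial allyl‑Bpin in the Cu‑catalysed asymmetric ketone allylation of 5, then install the chain by Z‑selective Ru‑catalysed cross‑metathesis of the resulting allyl carbinol with hept‑1‑ene to give 7 directly; this removes Steps 1, 2 and 5.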